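A direct plan would silylate 2-methoxyresorcinol, add the fourth ring oxygen by C–H borylation/oxidation
and close a benzofuran by an intramolecular Heck reaction (iodo ester A1).
It would then extend the side chain to the silylated (S)-carbinol A2, cleave the furan C2=C3 bond with ozone (keto formate A3)
and let the ketone enolate take the formyl group from oxygen, which would close the lactol.
The Heck closure would be weak: one of two equivalent C–I bonds would have to react alone.
The ozonolysis with O-to-C formyl transfer would be weaker: unprecedented, with three ozone-sensitive silyloxyarenes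
and an enolate that could expel the C9 silyloxy group instead of adding.
The build-up would be linear: some ten steps on an achiral benzofuran before the one stereocentre is set.

The new route disconnects C3–C4 and treats the β-keto-lactol as a 5-alkoxy-2-isoxazoline. In one operation, a Huisgen cycloaddition of the ring A nitrile oxide 17 to the enantiopure 4H-1,3-dioxin 15 (the cyclic enol acetal of an (S)-aldol aldehyde) forms the C3–C4 and C2–O bonds, sets C3 from C9, and locks ketone, aldehyde and carbinol in a bicycle that cannot dehydrate or undergo retro-aldol cleavage. N–O cleavage then makes C2 a hemiacetal, so that after debenzylation the template leaves as pivalaldehyde and the lactol closes on O1 without acid or base. No benzofuran, Heck reaction, ozonolysis or formyl transfer occurs, and two fragments of six and five steps are joined late.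

Key step: step 12

Remark: target atoms are numbered as in chroman-4-one (C9 = carbinol carbon); C2 and C3 can epimerise by lactol ring opening and enolisation, so C2 is taken to settle as the 2,3-trans (2S) anomer, while the route delivers C3 as R.

Step 1
Reactants: 1 2,4,6-trihydroxytoluene
Product: 2 2,4,6-trihydroxy-3-methylbenzaldehyde
Conditions: POCl3, DMF, EtOAc, 0 °C to rt; then H2O, 50 °C
Reagents that add atoms: N,N-dimethylformamide CN(C)C=O (formyl carbon); water O (formyl oxygen)
Why: Vilsmeier–Haack formylation of the phloroglucinol ring at one of its two equivalent free positions, where precipitation of the iminium salt should stop the reaction after one formyl group.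

Step 2
Reactants: 2 2,4,6-trihydroxy-3-methylbenzaldehyde
Product: 3 2,4,6-tris(benzyloxy)-3-methylbenzaldehyde
Conditions: BnBr, K2CO3, DMF, 60 °C
Reagents that add atoms: benzyl bromide BrCc1ccccc1
Why: Williamson ether synthesis, in which the formyl group lowers the C-nucleophilicity of the ring so that O-benzylation should prevail; benzyl ethers cannot migrate between neighbouring oxygens later.

Step 3
Reactants: 3 2,4,6-tris(benzyloxy)-3-methylbenzaldehyde
Product: 5 2,4,6-tris(benzyloxy)-3-methylphenol, via aryl formate 4 (not isolated)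
Conditions: mCPBA, NaHCO3, CH2Cl2, 0 °C to rt; then K2CO3 (cat.), MeOH, rt
Reagents that add atoms: 3-chloroperoxybenzoic acid OOC(=O)c1cccc(Cl)c1 (phenol oxygen)
Why: Baeyer–Villiger oxidation of a 2,4,6-trialkoxybenzaldehyde, in which the electron-rich aryl group migrates, then methanolysis of the formate; the first formyl group thus becomes the oxygen of the future 6-methoxy group.

Step 4
Reactants: 5 2,4,6-tris(benzyloxy)-3-methylphenol
Product: 6 1,3,5-tris(benzyloxy)-2-methoxy-4-methylbenzene
Conditions: MeI, K2CO3, DMF, rt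
Reagents that add atoms: iodomethane CI
Why: Williamson O-methylation of the only free phenol places the methyl ether between two benzyloxy groups, the pattern that ends as 6-OMe between free 5-OH and 7-OH.

Step 5
Reactants: 6 1,3,5-tris(benzyloxy)-2-methoxy-4-methylbenzene
Product: 7 2,4,6-tris(benzyloxy)-3-methoxy-5-methylbenzaldehyde
Conditions: POCl3, DMF, 0 °C to rt; then H2O, rt
Reagents that add atoms: N,N-dimethylformamide CN(C)C=O (formyl carbon); water O (formyl oxygen)
Why: Vilsmeier–Haack formylation at the single remaining ring position, activated by two ortho and one para benzyloxy group; this carbon becomes C4 of the target.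

Step 6
Reactants: 7 2,4,6-tris(benzyloxy)-3-methoxy-5-methylbenzaldehyde
Product: 8 (E)-2,4,6-tris(benzyloxy)-3-methoxy-5-methylbenzaldehyde oxime
Conditions: NH2OH·HCl, NaOAc, EtOH/THF, 50 °C
Reagents that add atoms: hydroxylamine hydrochloride NO.Cl
Why: Oxime condensation of the hindered aldehyde; the oxime geometry is lost when the nitrile oxide is made.

Step 7
Reactants: 9 ethyl 3-[4-(benzyloxy)phenyl]-3-oxopropanoate
Product: 10 ethyl (3S)-3-[4-(benzyloxy)phenyl]-3-hydroxypropanoate
Conditions: RuCl[(S,S)-TsDPEN](p-cymene) (cat.), HCO2H/Et3N (5:2), DMF, 40 °C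
Reagents that add atoms: none
Why: Noyori asymmetric transfer hydrogenation of an aryl β-keto ester; the (S,S)-catalyst should deliver hydride to the face that gives (S)-1-aryl carbinols, which sets C9, the only stereocentre that comes from a reagent.

Step 8
Reactants: 10 ethyl (3S)-3-[4-(benzyloxy)phenyl]-3-hydroxypropanoate
Product: 11 (3S)-3-[4-(benzyloxy)phenyl]-3-hydroxypropanoic acid
Conditions: LiOH, THF/H2O, 0 °C; then 1 M HCl to pH 3, 0 °C
Reagents that add atoms: lithium hydroxide [Li+].[OH-] (carboxyl oxygen)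
Why: Ester saponification at 0 °C, which does not touch the carbinol centre; the cold, brief acidification should avoid ionisation of the 4-alkoxybenzylic alcohol.

Step 9
Reactants: 11 (3S)-3-[4-(benzyloxy)phenyl]-3-hydroxypropanoic acid
Product: 12 (2R,6S)-6-[4-(benzyloxy)phenyl]-2-tert-butyl-1,3-dioxan-4-one
Conditions: t-BuCHO, pyridinium p-toluenesulfonate (cat.), 4 Å MS, CH2Cl2, reflux; crystallisation
Reagents that add atoms: pivalaldehyde CC(C)(C)C=O
Why: Acid-catalysed acetalisation of a β-hydroxy acid with pivalaldehyde to the 1,3-dioxan-4-one; C2 is set under thermodynamic control cis to the 6-aryl group (both equatorial) and C6 is not touched.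

Step 10
Reactants: 12 (2R,6S)-6-[4-(benzyloxy)phenyl]-2-tert-butyl-1,3-dioxan-4-one
Product: 13 (2R,6S)-6-[4-(benzyloxy)phenyl]-2-tert-butyl-1,3-dioxan-4-ol (C4 epimers)
Conditions: i-Bu2AlH, CH2Cl2, −78 °C; aq KNaC4H4O6
Reagents that add atoms: none
Why: Partial reduction of the lactone to the lactol by i-Bu2AlH at low temperature, where the tetrahedral aluminate is stable; the new hemiacetal centre is removed in the next step.

Step 11
Reactants: 13 (2R,6S)-6-[4-(benzyloxy)phenyl]-2-tert-butyl-1,3-dioxan-4-ol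
Product: 15 (2S,4S)-4-[4-(benzyloxy)phenyl]-2-tert-butyl-4H-1,3-dioxin, via anomeric mesylate 14 (not isolated)
Conditions: MsCl, Et3N, CH2Cl2, −20 °C to rt; Et3N-deactivated SiO2
Reagents that add atoms: methanesulfonyl chloride CS(=O)(=O)Cl (present only in 14)
Why: Lactol dehydration as in glycal synthesis: the mesylate ionises to the oxocarbenium ion, which Et3N deprotonates at the only adjacent CH2; no stereocentre is touched (the C2 descriptor changes from R to S by the priority rules only).

Step 12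
Reactants: 8 (E)-2,4,6-tris(benzyloxy)-3-methoxy-5-methylbenzaldehyde oxime; 15 (2S,4S)-4-[4-(benzyloxy)phenyl]-2-tert-butyl-4H-1,3-dioxin
Product: 18 (3aR,4S,6R,7aR)-4-[4-(benzyloxy)phenyl]-6-tert-butyl-3-[2,4,6-tris(benzyloxy)-3-methoxy-5-methylphenyl]-3a,7a-dihydro-4H,6H-[1,3]dioxino[5,4-d]isoxazole, via hydroximoyl chloride 16 (not isolated), via nitrile oxide 17 (not isolated)
Conditions: NCS, DMF, rt; then Et3N, CH2Cl2, 0 °C, aqueous wash, drying; then 15, PhMe (1 M), 4 Å MS, 50 °C, dark
Reagents that add atoms: N-chlorosuccinimide O=C1CCC(=O)N1Cl (chlorine, present only in 16)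
Why: Huisgen 1,3-dipolar cycloaddition: base takes HCl from 16, the nitrile oxide 17 persists because both ortho positions carry benzyloxy groups, and it adds in a concerted, asynchronous [3+2] manner across the enol-ether C5=C6 bond of 15. The closest known reactions are the additions of aryl nitrile oxides to 2,3-dihydrofuran, 3,4-dihydro-2H-pyran and glycals, which give 5-alkoxy-2-isoxazolines. The one ring that is closed, the 2-isoxazoline, forms by this [3+2] cycloaddition, which makes the C3–C4 bond and the second C2–O bond of the target (C3–C3a and O1–C7a of 18) at once. C3a (C3 of the target) is controlled by C4 of 15 (C9 of the target): the equatorial tert-butyl group fixes the half-chair, the dipole approaches the face that carries only the two axial hydrogens, and its aryl group, which must pass over C4, stays away from the 4-aryl group, so the new C–C bond is trans to that group; C7a follows from the suprafacial addition (cis fusion) and C6 is untouched. The step needs regiocontrol, secured by the polarisation of the enol ether (nucleophilic β-carbon to the dipole carbon, dipole oxygen to the acetal carbon), face control as described, and chemoselectivity, secured because 15 has no other reactive π bond and 17 does not dimerise. The product stores the ketone as C=N, the aldehyde as an acetal carbon and the carbinol as a ring ether, so that neither retro-aldol cleavage nor dehydration to a chromone is possible until the end.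

Step 13
Reactants: 18 (3aR,4S,6R,7aR)-4-[4-(benzyloxy)phenyl]-6-tert-butyl-3-[2,4,6-tris(benzyloxy)-3-methoxy-5-methylphenyl]-3a,7a-dihydro-4H,6H-[1,3]dioxino[5,4-d]isoxazole
Product: 20 [(2R,4S,5R,6S)-6-[4-(benzyloxy)phenyl]-2-tert-butyl-4-hydroxy-1,3-dioxan-5-yl][2,4,6-tris(benzyloxy)-3-methoxy-5-methylphenyl]methanone, via hydroxy imine 19 (not isolated)
Conditions: Raney Ni (W-2), H2 (1 atm), B(OH)3, THF/MeOH/H2O, rt
Reagents that add atoms: water O (ketone oxygen)
Why: Hydrogenolysis of the isoxazoline N–O bond and boric acid-buffered hydrolysis of the β-hydroxy imine, the standard unmasking of a 2-isoxazoline to an aldol; here the β-hydroxy group is the hemiacetal OH of a 4-hydroxy-1,3-dioxane, so the aldehyde stays masked, aryl benzyl ethers should largely survive (any that are lost are due for removal in step 14), and C5 of the dioxane (C3 of the target) keeps its equatorial, more stable configuration.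

Step 14
Reactants: 20 [(2R,4S,5R,6S)-6-[4-(benzyloxy)phenyl]-2-tert-butyl-4-hydroxy-1,3-dioxan-5-yl][2,4,6-tris(benzyloxy)-3-methoxy-5-methylphenyl]methanone
Product: 22 (2S,3R)-2,5,7-trihydroxy-3-[(S)-hydroxy(4-hydroxyphenyl)methyl]-6-methoxy-8-methylchroman-4-one, via tetraphenol keto-lactol 21 (not isolated)
Conditions: H2 (1 atm), Pd(OH)2/C, THF/MeOH/H2O, rt; filtration; concentration below 30 °C
Reagents that add atoms: none
Why: Hydrogenolysis of the four aryl benzyl ethers, after which ring–chain tautomerism of the hemiacetal (hemiacetal exchange) should release pivalaldehyde and the C9 hydroxyl while O1–H captures the aldehyde as the six-membered lactol, without acid or base; C9 is untouched, C3 is delivered as R and C2 should settle as the 2,3-trans (2S) anomer.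

**Compound list**

1 | 2,4,6-trihydroxytoluene | Cc1c(O)cc(O)cc1O | starting material
2 | 2,4,6-trihydroxy-3-methylbenzaldehyde | O=Cc1c(O)cc(O)c(C)c1O | intermediate
3 | 2,4,6-tris(benzyloxy)-3-methylbenzaldehyde | O=Cc1c(OCc2ccccc2)cc(OCc2ccccc2)c(C)c1OCc1ccccc1 | intermediate
4 | 2,4,6-tris(benzyloxy)-3-methylphenyl formate | O=COc1c(OCc2ccccc2)cc(OCc2ccccc2)c(C)c1OCc1ccccc1 | intermediate
5 | 2,4,6-tris(benzyloxy)-3-methylphenol | Oc1c(OCc2ccccc2)cc(OCc2ccccc2)c(C)c1OCc1ccccc1 | intermediate
6 | 1,3,5-tris(benzyloxy)-2-methoxy-4-methylbenzene | COc1c(OCc2ccccc2)cc(OCc2ccccc2)c(C)c1OCc1ccccc1 | intermediate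
7 | 2,4,6-tris(benzyloxy)-3-methoxy-5-methylbenzaldehyde | COc1c(OCc2ccccc2)c(C=O)c(OCc2ccccc2)c(C)c1OCc1ccccc1 | intermediate
8 | (E)-2,4,6-tris(benzyloxy)-3-methoxy-5-methylbenzaldehyde oxime | COc1c(OCc2ccccc2)c(/C=N/O)c(OCc2ccccc2)c(C)c1OCc1ccccc1 | intermediate
9 | ethyl 3-[4-(benzyloxy)phenyl]-3-oxopropanoate | CCOC(=O)CC(=O)c1ccc(OCc2ccccc2)cc1 | starting material
10 | ethyl (3S)-3-[4-(benzyloxy)phenyl]-3-hydroxypropanoate | CCOC(=O)C[C@H](O)c1ccc(OCc2ccccc2)cc1 | intermediate
11 | (3S)-3-[4-(benzyloxy)phenyl]-3-hydroxypropanoic acid | OC(=O)C[C@H](O)c1ccc(OCc2ccccc2)cc1 | intermediate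
12 | (2R,6S)-6-[4-(benzyloxy)phenyl]-2-tert-butyl-1,3-dioxan-4-one | O=C1C[C@@H](c2ccc(OCc3ccccc3)cc2)O[C@@H](C(C)(C)C)O1 | intermediate
13 | (2R,6S)-6-[4-(benzyloxy)phenyl]-2-tert-butyl-1,3-dioxan-4-ol (C4 epimers) | OC1C[C@@H](c2ccc(OCc3ccccc3)cc2)O[C@@H](C(C)(C)C)O1 | intermediate
14 | (2R,6S)-6-[4-(benzyloxy)phenyl]-2-tert-butyl-1,3-dioxan-4-yl methanesulfonate | CS(=O)(=O)OC1C[C@@H](c2ccc(OCc3ccccc3)cc2)O[C@@H](C(C)(C)C)O1 | intermediate
15 | (2S,4S)-4-[4-(benzyloxy)phenyl]-2-tert-butyl-4H-1,3-dioxin | C1=CO[C@H](C(C)(C)C)O[C@@H]1c1ccc(OCc2ccccc2)cc1 | intermediate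
16 | N-hydroxy-2,4,6-tris(benzyloxy)-3-methoxy-5-methylbenzenecarboximidoyl chloride | COc1c(OCc2ccccc2)c(C(Cl)=NO)c(OCc2ccccc2)c(C)c1OCc1ccccc1 | intermediate
17 | 2,4,6-tris(benzyloxy)-3-methoxy-5-methylbenzonitrile oxide | COc1c(OCc2ccccc2)c(C#[N+][O-])c(OCc2ccccc2)c(C)c1OCc1ccccc1 | intermediate
18 | (3aR,4S,6R,7aR)-4-[4-(benzyloxy)phenyl]-6-tert-butyl-3-[2,4,6-tris(benzyloxy)-3-methoxy-5-methylphenyl]-3a,7a-dihydro-4H,6H-[1,3]dioxino[5,4-d]isoxazole (ring atoms O1–N2=C3–C3a–C4–O5–C6–O7–C7a; C7a bonded to O1 and O7) | O1N=C(c2c(OCc3ccccc3)c(C)c(OCc3ccccc3)c(OC)c2OCc2ccccc2)[C@H]2[C@@H]1O[C@H](C(C)(C)C)O[C@@H]2c1ccc(OCc2ccccc2)cc1 | intermediate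
19 | (2R,4S,5R,6S)-6-[4-(benzyloxy)phenyl]-2-tert-butyl-5-{imino[2,4,6-tris(benzyloxy)-3-methoxy-5-methylphenyl]methyl}-1,3-dioxan-4-ol | N=C(c1c(OCc2ccccc2)c(C)c(OCc2ccccc2)c(OC)c1OCc1ccccc1)[C@H]1[C@@H](O)O[C@H](C(C)(C)C)O[C@@H]1c1ccc(OCc2ccccc2)cc1 | intermediate
20 | [(2R,4S,5R,6S)-6-[4-(benzyloxy)phenyl]-2-tert-butyl-4-hydroxy-1,3-dioxan-5-yl][2,4,6-tris(benzyloxy)-3-methoxy-5-methylphenyl]methanone (C4 as formed; the lactol may anomerise) | O=C(c1c(OCc2ccccc2)c(C)c(OCc2ccccc2)c(OC)c1OCc1ccccc1)[C@H]1[C@@H](O)O[C@H](C(C)(C)C)O[C@@H]1c1ccc(OCc2ccccc2)cc1 | intermediate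
21 | [(2R,4S,5R,6S)-2-tert-butyl-4-hydroxy-6-(4-hydroxyphenyl)-1,3-dioxan-5-yl](2,4,6-trihydroxy-3-methoxy-5-methylphenyl)methanone | O=C(c1c(O)c(C)c(O)c(OC)c1O)[C@H]1[C@@H](O)O[C@H](C(C)(C)C)O[C@@H]1c1ccc(O)cc1 | intermediate
22 | (2S,3R)-2,5,7-trihydroxy-3-[(S)-hydroxy(4-hydroxyphenyl)methyl]-6-methoxy-8-methylchroman-4-one | COc1c(O)c(C)c2c(c1O)C(=O)[C@H]([C@H](O)c1ccc(O)cc1)[C@@H](O)O2 | target

Total step count: 14. Longest linear sequence: 9 steps (steps 1–6 and 12–14); the dioxin branch (steps 7–11) is five steps.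

**Steps most likely to fail**

Step 12 (key cycloaddition). The bimolecular addition of a hindered, electron-rich dipole to a cis-disubstituted enol ether may be too slow. Isomerisation of 17 to the isocyanate, retro-[4+2] fragmentation or acid-induced ionisation of 15, or addition to the other face could then take over. The fallback makes the same C3–C4 bond by an aldol reaction and sets out from 12 and 7. The lithium enolate of 12 (LiN(i-Pr)2, THF, −78 °C) should add to 7 trans to the 6-aryl group to give (2R,5R,6S)-6-[4-(benzyloxy)phenyl]-2-tert-butyl-5-{hydroxy[2,4,6-tris(benzyloxy)-3-methoxy-5-methylphenyl]methyl}-1,3-dioxan-4-one F1. Reduction of the lactone with i-Bu2AlH at −78 °C would give the corresponding 1,3-dioxan-4-ol F2. Oxidation of the benzylic carbinol with MnO2 would then return to the route at 20.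

Step 13 (N–O cleavage and imine hydrolysis). The hindered, electron-rich ketimine may hydrolyse slowly. The hemiacetal may also collapse while O1 is still benzylated, so that the open β-imino or β-keto aldehyde tautomerises to an enaminone or loses the C9 oxygen by β-elimination. The fallback reverses the order of unmasking and sets out from 18. Hydrogenolysis of the benzyl ethers first (H2, Pd(OH)2/C, EtOAc, rt) would give 2-[(3aR,4S,6R,7aR)-6-tert-butyl-4-(4-hydroxyphenyl)-3a,7a-dihydro-4H,6H-[1,3]dioxino[5,4-d]isoxazol-3-yl]-4-methoxy-6-methylbenzene-1,3,5-triol F3. N–O hydrogenolysis (Raney Ni, H2, B(OH)3, MeOH/H2O) would then pass through (2R,4S,5R,6S)-2-tert-butyl-6-(4-hydroxyphenyl)-5-[imino(2,4,6-trihydroxy-3-methoxy-5-methylphenyl)methyl]-1,3-dioxan-4-ol F4. With O1–H already in place to trap the aldehyde, hydrolysis of F4 comes back to the route at 21, which collapses to 22 as in step 14.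

Step 11 (dehydration to the dioxin). The product is a vinylogous, 4-alkoxybenzylic acetal. Under the slightly acidic conditions of mesylate formation it may ionise, with racemisation at C4 or a Ferrier-type rearrangement, or the elimination may stay incomplete. The fallback avoids any oxocarbenium ion and sets out from 12. Enolisation and O-phosphorylation (KN(SiMe3)2, (PhO)2P(O)Cl, THF, −78 °C) would give (2R,4S)-4-[4-(benzyloxy)phenyl]-2-tert-butyl-4H-1,3-dioxin-6-yl diphenyl phosphate F5. Palladium-catalysed reduction of this ketene acetal phosphate (Pd(PPh3)4, Bu3SnH, THF) would come back to the route at 15.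

**Further compounds**

F1 | step 12 | (2R,5R,6S)-6-[4-(benzyloxy)phenyl]-2-tert-butyl-5-{hydroxy[2,4,6-tris(benzyloxy)-3-methoxy-5-methylphenyl]methyl}-1,3-dioxan-4-one (carbinol epimers) | O=C1[C@H](C(O)c2c(OCc3ccccc3)c(C)c(OCc3ccccc3)c(OC)c2OCc2ccccc2)[C@@H](c2ccc(OCc3ccccc3)cc2)O[C@@H](C(C)(C)C)O1
F2 | step 12 | (2R,5R,6S)-6-[4-(benzyloxy)phenyl]-2-tert-butyl-5-{hydroxy[2,4,6-tris(benzyloxy)-3-methoxy-5-methylphenyl]methyl}-1,3-dioxan-4-ol (epimers at C4 and at the carbinol) | OC1[C@H](C(O)c2c(OCc3ccccc3)c(C)c(OCc3ccccc3)c(OC)c2OCc2ccccc2)[C@@H](c2ccc(OCc3ccccc3)cc2)O[C@@H](C(C)(C)C)O1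
F3 | step 13 | 2-[(3aR,4S,6R,7aR)-6-tert-butyl-4-(4-hydroxyphenyl)-3a,7a-dihydro-4H,6H-[1,3]dioxino[5,4-d]isoxazol-3-yl]-4-methoxy-6-methylbenzene-1,3,5-triol | O1N=C(c2c(O)c(C)c(O)c(OC)c2O)[C@H]2[C@@H]1O[C@H](C(C)(C)C)O[C@@H]2c1ccc(O)cc1
F4 | step 13 | (2R,4S,5R,6S)-2-tert-butyl-6-(4-hydroxyphenyl)-5-[imino(2,4,6-trihydroxy-3-methoxy-5-methylphenyl)methyl]-1,3-dioxan-4-ol | N=C(c1c(O)c(C)c(O)c(OC)c1O)[C@H]1[C@@H](O)O[C@H](C(C)(C)C)O[C@@H]1c1ccc(O)cc1
F5 | step 11 | (2R,4S)-4-[4-(benzyloxy)phenyl]-2-tert-butyl-4H-1,3-dioxin-6-yl diphenyl phosphate | O=P(Oc1ccccc1)(Oc1ccccc1)OC1=C[C@@H](c2ccc(OCc3ccccc3)cc2)O[C@@H](C(C)(C)C)O1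
A1 | direct plan | ethyl 2-[7-iodo-5-methoxy-4,6-bis(triisopropylsilyloxy)-1-benzofuran-3-yl]acetate | CCOC(=O)Cc1coc2c(I)c(O[Si](C(C)C)(C(C)C)C(C)C)c(OC)c(O[Si](C(C)C)(C(C)C)C(C)C)c12
A2 | direct plan | 3-[(2S)-2-(tert-butyldimethylsilyloxy)-2-[4-(tert-butyldimethylsilyloxy)phenyl]ethyl]-5-methoxy-7-methyl-4,6-bis(triisopropylsilyloxy)-1-benzofuran | COc1c(O[Si](C(C)C)(C(C)C)C(C)C)c(C)c2occ(C[C@H](O[Si](C)(C)C(C)(C)C)c3ccc(O[Si](C)(C)C(C)(C)C)cc3)c2c1O[Si](C(C)C)(C(C)C)C(C)C
A3 | direct plan | 2-[(3S)-3-(tert-butyldimethylsilyloxy)-3-[4-(tert-butyldimethylsilyloxy)phenyl]propanoyl]-4-methoxy-6-methyl-3,5-bis(triisopropylsilyloxy)phenyl formate | COc1c(O[Si](C(C)C)(C(C)C)C(C)C)c(C)c(OC=O)c(C(=O)C[C@H](O[Si](C)(C)C(C)(C)C)c2ccc(O[Si](C)(C)C(C)(C)C)cc2)c1O[Si](C(C)C)(C(C)C)C(C)C
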